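The readings are calculated with made-up constants; noise was put on by code.

In a one-step world each reagent gives one target, so the reagent charged, where it is the smaller charge, tells the target we get.

| flask | starting material | second substrate | reagent | free catalyst | remark | time |
|---|---|---|---|---|---|---|
| maple | 0.056 M | 0.029 M | 0.0448 M | 2.8 mM | run made earlier |  |
| larch | 0.056 M | 0.096 M | 0.0448 M | 2.8 mM | run made earlier |  |
| oak | 0.056 M | 0.056 M | 0.036 M | 2.8 mM | run made earlier |  |
| Friday's | 0.056 M | 0.0560 M | 0.0250 M | 2.0 mM |  | 3.0 d |
| Sunday's | 0.040 M | 0.0560 M | 0.100 M | 2.8 mM |  | 3.0 d |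
| Thursday's | 0.056 M | 0.0800 M | 0.0448 M | 6.0 mM |  | 3.0 d |
| Monday's | 0.056 M | 0.0560 M | 0.0448 M | 2.8 mM |  | 3.0 d |
| Saturday's | 0.056 M | 0.0300 M | 0.0250 M | 2.0 mM |  | 3.0 d |
| Tuesday's | 0.056 M | 0.0200 M | 0.0448 M | 2.8 mM |  | 3.0 d |

| run | time / h | target / % |
|---|---|---|
| maple | 6.00 | 13.3 |
| maple | 12.0 | 23.4 |
| maple | 20.0 | 32.2 |
| maple | 25.0 | 36.1 |
| maple | 30.0 | 38.4 |
| maple | 40.0 | 42.4 |
| larch | 6.00 | 10.4 |
| larch | 12.0 | 17.1 |
| larch | 20.0 | 21.7 |
| larch | 25.0 | 22.6 |
| larch | 30.0 | 23.5 |
| larch | 40.0 | 24.0 |
| oak | 3.00 | 5.2 |
| oak | 5.00 | 8.5 |
| oak | 10.0 | 15.9 |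
| oak | 20.0 | 22.6 |
| oak | 40.0 | 26.5 |

(scatter of a reading: 0.3 percentage points)

- all flasks from highest to lowest amount of target, in percent of the starting material charged, at 3.0 d (Friday's / Sunday's / Thursday's / Monday's / Saturday's / Tuesday's)
- the amount of target, in percent of the starting material charged of the flask you put first, at 3.0 d
- the amount of target, in percent of the starting material charged of the flask you put last, at 3.0 d

- in percentages every species weighs as the starting material in it: one side product counts as two
- steps thought possible: starting material + free catalyst <-> catalyst intermediate A; reagent + catalyst intermediate A -> free catalyst + target; second substrate + free catalyst <-> catalyst intermediate B; reagent + catalyst intermediate B -> free catalyst + second product; starting material + target -> side product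
- no earlier run changes the charge of free catalyst; that part of a forecast is a guess

Larch and maple carry the same 0.0448 M of reagent on the same 0.056 M of starting material, which in that world allows 80.0% of target. Yet at 40.0 h larch reads 24.0% and maple reads 42.4%.

The two runs differ in second substrate, which can take reagent through catalyst intermediate B to second product. So we suppose that in these runs the reagent, the limiting reagent, is shared. The last two larch readings differ by 0.5 percentage points, so we count its 0.0448 M of reagent as taken up: target took 0.01344 M and second product the rest.

S = [(c(reagent) − c(target)) / c(second substrate)] / [c(target) / c(starting material)] = 1.36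

This S, read off the larch readings, is the selectivity factor: how many times more readily second substrate takes reagent than the same amount of starting material does. If the reagent is all taken up, and the charged amounts stand in for the amounts as they fall, the target as a share of the starting material charged is then

c(reagent) / (c(starting material) + S c(second substrate))

Oak, which played no part in S, checks this: the rule gives 27.2%, and its last reading is 26.5%. For the new flasks we reckon:

Sunday's 86.0%, Tuesday's 53.8%, Monday's 33.9%

Thursday's 27.2%, Saturday's 25.8%, Friday's 18.9%

Some of these figures are held loosely. Sunday's has more reagent than both substrates together, 0.100 M against 0.0960 M, so the rule's count of the reagent all taken up does not apply to Sunday's, and its end is a matter of time. For Friday's and Saturday's, if rate follows catalyst, which is a guess, oak's 40.0 h stretches to 56.0 h at 2.0 mM, still shorter than 3.0 d.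

The forecast gives our order, Sunday's > Tuesday's > Monday's > Thursday's > Saturday's > Friday's, with 18.5% last and 78% first, lower than our Sunday's figure, saying “Sunday has reagent in excess, so it is limited by rate rather than reagent”.

The flasks give Sunday's > Tuesday's > Monday's > Thursday's > Saturday's > Friday's, from 82.4% down to 17.5%.

    starting material + free catalyst ⇌ catalyst intermediate A (K = 13.0 M⁻¹, k = 0.00600 M⁻¹ s⁻¹)
    reagent + catalyst intermediate A → free catalyst + target (k = 0.0160 M⁻¹ s⁻¹)
    second substrate + free catalyst ⇌ catalyst intermediate B (K = 11.0 M⁻¹, k = 0.00660 M⁻¹ s⁻¹)
    reagent + catalyst intermediate B → free catalyst + second product (k = 0.0250 M⁻¹ s⁻¹)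
    starting material + target → side product (k = 1.40 × 10⁻⁵ M⁻¹ s⁻¹)

Friday's ends below our 18.9%; it holds 4.79% of side product, and at 3.00 d target is made at 0.265 of the rate at which it is used up. We put S to use once more on a neighbour of Friday's with 0.095 M of second substrate, where the rule gives 13.5% and the flask gives 12.4%.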